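- I began at late times, with the last reading of each earlier run, at 15.0 min. The teal run had 63.5% of its electrophile left and the blue run 62.7%, though blue held 4.1 equiv of free base against teal's 2.3 equiv.

the same everywhere: electrophile 0.30 M
- teal: nucleophile 1.3 equiv; free base 2.3 equiv; run made earlier
- blue: nucleophile 1.3 equiv; free base 4.1 equiv; run made earlier
- Tuesday's: nucleophile 1.30 equiv; free base 2.00 equiv; time 30 min
- Friday's: nucleophile 1.30 equiv; free base 3.00 equiv; time 30 min

| run | time / min | electrophile / % | target / % |
|---|---|---|---|
| teal | 1.33 | 95.5 | 4.8 |
| teal | 3.00 | 90.4 | 10.0 |
| teal | 6.00 | 81.5 | 17.4 |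
| teal | 15.0 | 63.5 | 34.6 |
| blue | 4.00 | 87.2 | 12.8 |
| blue | 8.00 | 77.2 | 22.2 |
| blue | 12.0 | 69.1 | 29.9 |
| blue | 15.0 | 62.7 | 35.0 |

(readings scatter by 0.3 percentage points)

- part of the electrophile that has reacted at the end, Tuesday's
- part of the electrophile that has reacted at the end, Friday's
- what raising the equivalents of free base from its lowest to its highest value here does to the part of the electrophile that has reacted (changes below 5 percentage points count as none) (it falls / no change / it rises)

- That gap of 0.8 percentage points was smaller than the 5 points that counts. So I used one clock for Tuesday's and Friday's flasks, although Tuesday's 2.00 equiv lies below teal's.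
- I assumed each event takes one electrophile, the limiting reagent, and one nucleophile, at a rate first order in each. Then c(nucleophile) − c(electrophile) stays constant, and the ratio c(nucleophile)/c(electrophile) grows exponentially.
- In the teal run that ratio rose from 1.3 to 1.47. So that reading gave 83.5 min as the time for the ratio to grow by a factor of two, the ratio's doubling time.
- The asked 30 min is 0.359 doublings, which takes the ratio to 1.67.
- The constant excess divided by that ratio minus one gives the electrophile left, so I reckoned 55.1% reacted in both flasks.
- The weak link was resting on one teal reading. The blue run's last reading gave a doubling time of 80.8 min, and so 56.0% reacted.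
- The forecast gave 55% for Tuesday's, 55% for Friday's and no change, holding that “even 2.0 equiv of base stays in excess”.
- The flasks gave 56.4% for Tuesday's, 56.4% for Friday's and no change.

    electrophile + nucleophile → acid set free + target (k = 0.00150 M⁻¹ s⁻¹)
    nucleophile + acid set free ⇌ protonated nucleophile, settled at all times (K = 29.0 M⁻¹)
    acid set free + free base ⇌ salt of the base, settled at all times (K = 33000 M⁻¹)
    electrophile + target → side product (k = 2.50 × 10⁻⁴ M⁻¹ s⁻¹)
    crystals ⇌ target, rate k5*(cs5 - [target]) while solid is left; crystals form when [target] > cs5 (solubility = 0.150 M, k = 0.0370 s⁻¹)

- Tuesday's flask had not come to rest at 30 min, with 44% of its electrophile still there. At 300 min the doubling time gave 98.0% reacted, and the flask stood at 99.2%. Friday's flask, left until 80 min, gave 80.3% by the same count and 83.1% in the flask, with 11.3% side product. After 300 min, Tuesday's flask held, in percent of the electrophile charged, 0.828% electrophile, 16.3% side product and 82.9% target, with crystals counted in the target at 32.9%.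

Readings and results are simulated for an exercise, and the scatter is random.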